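Read at 2.0 min, the amber flask lies far beyond its last reading at 15.0 s, so the violet run, with the same charges of Ptn and Tsp, has to supply the later course.

| flask | Sub | Ptn | Tsp | remark | time | volume of the second phase over the first |
|---|---|---|---|---|---|---|
| amber | 0.10 M | 0.11 M | 0.050 M | the very flask that is asked about, followed so far |  |  |
| violet | 0.15 M | 0.11 M | 0.050 M | run made earlier |  |  |
| flask | 0.10 M | 0.110 M | 0.0500 M |  | 2.0 min | 1.0 |

| run | time / s | Sid / % | Sub.Ptn2 / % |
|---|---|---|---|
| amber | 10.0 | 4.3 | 5.6 |
| amber | 12.0 | 5.1 | 5.3 |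
| amber | 15.0 | 8.1 | 6.0 |
| violet | 10.0 | 5.6 | 5.2 |
| violet | 12.0 | 6.8 | 5.6 |
| violet | 25.0 | 13.6 | 5.1 |
| violet | 40.0 | 21.0 | 3.6 |
| violet | 50.0 | 23.4 | 3.7 |
| violet | 60.0 | 27.4 | 3.3 |
| violet | 80.0 | 31.4 | 4.1 |

(readings scatter by 0.5 percentage points)

- charges count per volume of the first phase; a concentration in a rate is the amount of a species over the volume of its own phase; every rate counts per litre of the first phase
- the earlier runs hold the two phases in the same ratio of volumes as the flask asked about
- a reading or a percentage of Sub.Ptn2 counts all its forms, free or not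

- the best time, 2.0 min at the latest, for Sid
- the amount of Sid, in percent of the Sub charged, at that time

A bench rule says that Sid grows from whatever Sub.Ptn2 stands in the flask. Between 12.0 s and 80.0 s, violet gains 25 percentage points of Sid while its Sub.Ptn2 readings average 4.23%. Dividing that rate by that level gives the turnover constant, 0.0855 /s: a first-order constant for Sid made per unit of Sub.Ptn2 standing, read with the scatter of the readings.

My own reckoning holds that level in amber and gives 43.4% of Sid at 2.0 min, still rising, so the latest time is best. The border comes from the charges. Tsp stands to Sub as 0.500, and if each Tsp removed one Sub, Sid would stop near 50.0%. The straight line reaches that after 2.30 min, later than 2.0 min, but with little room.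

The forecast gives 2 min and 38%, lower than my figure, and holds that “Nothing shows Sid being consumed”.

The flask gives 36.7% at 2.00 min.

    Ptn2 ⇌ Ptn, rate k1*([Ptn2] - [Ptn]/K1) per volume of the first phase (partition coefficient = 0.860, kL = 1.47 /s)
    Sub + Ptn2 ⇌ Sub.Ptn2 (K = 5.33 /M, k = 0.278 /M/s)
    Sub.Ptn2 ⇌ Prd, rate k3*([Sub.Ptn2] - [Prd]/K3) per volume of the first phase (partition coefficient = 1.10, kL = 0.0143 /s)
    Sub.Ptn2 → Sid (k = 0.139 /s)
    Sub + Tsp → Sub.Tsp (k = 0.696 /M/s)
    Sub.Ptn2 → Sid2 (k = 3.12 × 10⁻⁵ /s)

At 2.00 min the flask holds 2.38% of Sub.Ptn2, of which 1.52% is Prd, and the scheme has no step from Prd to Sid. The turnover constant, read in violet on the whole reading, gives 0.122 /min of the charged Sub on this amount and 0.0441 /min on the part without Prd; Sid in the flask gained 0.0815 /min from 1.60 min to 2.00 min, so the constant gives a range here, not a single pace. With 0.20 M of Tsp, the neighbour flask holds 0.277% of Sub.Ptn2 at 2.00 min, of which 0.259% is Prd, so the same range runs from 9.52 × 10⁻⁴ /min to 0.0142 /min, lower than the flask's. Computed, that neighbour flask stands at 9.27% of Sid, with 0.014% of its Sub left.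

(All runs were generated by integration with constants of no real substance, noise included.)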